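Labdane numbering (C1–C20) is used for all intermediates.

## Retrosynthetic overview

1. Target 23 ⇐ 18 (methyl 3-oxo-2α-(phenylsulfonyl)labda-8(17),13E-dien-15-oate) by desulfonylation, 3-ketone reduction, saponification and acetylation.
2. 18 ⇐ 16 in one operation. The C2–C10 bond of a 1-sulfonylbicyclo[3.1.0]hexan-2-one breaks and C9–C10 forms, so the five-membered ring C2–C3–C4–C5–C10 is enlarged by C1 to ring A while ring B closes and the C8=C17 methylene appears.
3. Enabling feature: in ring A, oxygen-bearing C3 and quaternary C10 stand 1,4 to each other (C3–C2–C1–C10), and C10 is also the ring A/ring B junction atom that carries C9. A C2–C10 bond therefore turns ring A into an acylcyclopropane (C1 as the one-carbon bridge) that is a latent C10 cation/C2=C3 enolate.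
4. 16 ⇐ iodide 10 + dichloroalkene 13 (from methyl geranate 11) + Me3SiCH2ZnCl by two stereodefined Negishi couplings at C8. 10 ⇐ diazo keto sulfone 9 (intramolecular cyclopropanation) ⇐ lactone 5 ⇐ 1 + 2 (asymmetric 1,4-addition sets C5).
5. Ring order: δ-lactone (temporary, opened in step 3); cyclopentanone and cyclopropane together (step 6); ring A by enlargement and ring B by closure together (step 11).

Key step: step 11

Assumption: the (R,R)-configured bis(oxazoline) is taken as the ligand that sends the copper carbenoid to the required alkene face in step 6. If the sense is the opposite, its (S,S) antipode is used.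

## Route

Step 1
Reactants: 1 5,6-dihydro-2H-pyran-2-one; 2 potassium trifluoro(prop-1-en-2-yl)borate
Product: 3 (S)-4-(prop-1-en-2-yl)tetrahydro-2H-pyran-2-one
Conditions: [Rh(cod)2]PF6 (3 mol %), (S)-BINAP (3.3 mol %), toluene/H2O 20:1, 105 °C
Reagents that add atoms: none
Why: The rhodium-catalysed asymmetric 1,4-addition of an alkenylboron reagent (Hayashi–Miyaura reaction) to an unsaturated δ-lactone, a standard acceptor class, should set C5 through the enantioface selection of the (S)-BINAP–alkenylrhodium species.

Step 2
Reactants: 3 (S)-4-(prop-1-en-2-yl)tetrahydro-2H-pyran-2-one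
Product: 5 (R)-3,3-dimethyl-4-(prop-1-en-2-yl)tetrahydro-2H-pyran-2-one, via monomethyl lactone 4 (not isolated)
Conditions: LDA (1.1 equiv), THF, −78 °C, then MeI; second charge LDA (1.3 equiv), −78 °C, then MeI, DMPU, −78 → 0 °C
Reagents that add atoms: iodomethane CI
Why: Two successive lactone enolate alkylations should build the C4 gem-dimethyl group, the transient α-stereocentre of 4 (methyl anti to isopropenyl) being erased and the non-acidic C5 left untouched.

Step 3
Reactants: 5 (R)-3,3-dimethyl-4-(prop-1-en-2-yl)tetrahydro-2H-pyran-2-one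
Product: 6 (R)-6-hydroxy-3,3-dimethyl-1-(phenylsulfonyl)-4-(prop-1-en-2-yl)hexan-2-one
Conditions: PhSO2CH3 (2.3 equiv), n-BuLi (2.2 equiv), THF, −78 → 0 °C; then 5, −78 → 0 °C; aq. NH4Cl
Reagents that add atoms: methyl phenyl sulfone CS(=O)(=O)c1ccccc1
Why: Claisen-type acylation of the sulfonyl carbanion by the non-enolisable lactone should open the ring, bring in C2 with its activating group and free the C7 hydroxyl, while the second equivalent of carbanion deprotonates the β-keto sulfone and so prevents over-addition.

Step 4
Reactants: 6 (R)-6-hydroxy-3,3-dimethyl-1-(phenylsulfonyl)-4-(prop-1-en-2-yl)hexan-2-one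
Product: 7 (R)-1-diazo-6-hydroxy-3,3-dimethyl-1-(phenylsulfonyl)-4-(prop-1-en-2-yl)hexan-2-one
Conditions: 4-acetamidobenzenesulfonyl azide, Et3N, MeCN, 0 → 23 °C
Reagents that add atoms: 4-acetamidobenzenesulfonyl azide CC(=O)Nc1ccc(cc1)S(=O)(=O)N=[N+]=[N-]
Why: Regitz diazo transfer to the doubly activated C2 methylene is a standard reaction that tolerates the free primary alcohol and the alkene.

Step 5
Reactants: 7 (R)-1-diazo-6-hydroxy-3,3-dimethyl-1-(phenylsulfonyl)-4-(prop-1-en-2-yl)hexan-2-one
Product: 9 (R)-1-diazo-6-iodo-3,3-dimethyl-1-(phenylsulfonyl)-4-(prop-1-en-2-yl)hexan-2-one, via mesylate 8 (not isolated)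
Conditions: MsCl, Et3N, CH2Cl2, 0 °C; solvent change; NaI, acetone, 50 °C
Reagents that add atoms: methanesulfonyl chloride CS(=O)(=O)Cl (stays only in 8); sodium iodide [Na+].[I-]
Why: Mesylation and Finkelstein displacement should turn C7–OH into C7–I without phosphines (which attack diazo groups), and they come after the diazo transfer so that C2 no longer carries a nucleophilic C–H that could alkylate C7.

Step 6
Reactants: 9 (R)-1-diazo-6-iodo-3,3-dimethyl-1-(phenylsulfonyl)-4-(prop-1-en-2-yl)hexan-2-one
Product: 10 (1S,4S,5R)-4-(2-iodoethyl)-3,3,5-trimethyl-1-(phenylsulfonyl)bicyclo[3.1.0]hexan-2-one (iodoethyl chain anti to the cyclopropane CH2)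
Conditions: (CuOTf)2·C6H6 (5 mol %), 2,2'-(propane-2,2-diyl)bis[(4R)-4-isopropyl-4,5-dihydrooxazole] (12 mol %), toluene, slow addition, 25 → 50 °C
Reagents that add atoms: none
Why: The catalytic asymmetric intramolecular cyclopropanation of α-diazo-β-keto sulfones by a copper carbenoid should join C2 to C10 and C1, the short tether enforcing the cis-fused bicycle and the chiral ligand choosing the isopropenyl face so that C1 ends anti to the C5 side chain (C2 and C10 set).

Step 7
Reactants: 11 methyl (2E)-geranate
Product: 12 methyl (E)-3-methyl-6-oxohex-2-enoate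
Conditions: O3 (1.0 equiv), CH2Cl2, −78 °C; Me2S, −78 → 23 °C
Reagents that add atoms: ozone [O-][O+]=O
Why: Ozonolysis with one equivalent of ozone should cleave only the electron-rich trisubstituted alkene and leave the ester-conjugated 13E alkene with its geometry.

Step 8
Reactants: 12 methyl (E)-3-methyl-6-oxohex-2-enoate
Product: 13 methyl (E)-7,7-dichloro-3-methylhepta-2,6-dienoate
Conditions: PPh3 (4 equiv), CCl4, MeCN, 0 → 23 °C
Reagents that add atoms: tetrachloromethane ClC(Cl)(Cl)Cl
Why: The gem-dichloro-olefination of an aldehyde with Ph3P=CCl2 (dichloro variant of the Ramirez/Corey–Fuchs olefination) should install C8 as a carbon that can be substituted twice.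

Step 9
Reactants: 10 (1S,4S,5R)-4-(2-iodoethyl)-3,3,5-trimethyl-1-(phenylsulfonyl)bicyclo[3.1.0]hexan-2-one; 13 methyl (E)-7,7-dichloro-3-methylhepta-2,6-dienoate
Product: 15 methyl (2E,6Z)-7-chloro-3-methyl-9-[bicyclic core of 10]nona-2,6-dienoate, via alkylzinc iodide 14 (not isolated)
Conditions: Zn dust (activated), LiCl, THF, 25–35 °C; then 13, PdCl2(DPEphos) (3 mol %), THF/DMF, 23 °C
Reagents that add atoms: zinc [Zn] (stays only in 14)
Why: The trans-selective Negishi monoalkylation of a 1,1-dichloro-1-alkene should replace only the less hindered chloride trans to C11, so that C7 ends trans to C11, and the mild alkylzinc halide should spare ketone, ester, sulfone and cyclopropane.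

Step 10
Reactants: 15 methyl (2E,6Z)-7-chloro-3-methyl-9-[bicyclic core of 10]nona-2,6-dienoate
Product: 16 methyl (2E,6Z)-3-methyl-7-[(trimethylsilyl)methyl]-9-[bicyclic core of 10]nona-2,6-dienoate
Conditions: Me3SiCH2MgCl, ZnCl2, THF, 0 °C; then 15, Pd(P(t-Bu)3)2 (5 mol %), THF/NMP, 50 °C
Reagents that add atoms: (trimethylsilyl)methylmagnesium chloride C[Si](C)(C)C[Mg]Cl
Why: A second Negishi substitution of the remaining alkenyl chloride with retention, the bulky electron-rich phosphine suppressing isomerisation, should place C17 with its silyl group cis to C11 and complete the stereodefined allylsilane.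

Step 11
Reactants: 16 methyl (2E,6Z)-3-methyl-7-[(trimethylsilyl)methyl]-9-[bicyclic core of 10]nona-2,6-dienoate
Product: 18 methyl 3-oxo-2α-(phenylsulfonyl)labda-8(17),13E-dien-15-oate, via trichlorostannyl enolate 17 (not isolated)
Conditions: SnCl4 (2.5 equiv), 2,6-di-tert-butyl-4-methylpyridine (0.5 equiv), CH2Cl2, −78 → −30 °C; aq. NaHCO3
Reagents that add atoms: tin tetrachloride Cl[Sn](Cl)(Cl)Cl (stays only in 17)
Why: Proposed new method: SnCl4 binds the C3 ketone/sulfonyl pair, the C2–C10 bond (the zero-atom bridge of the bicyclo[3.1.0]hexanone) ionises towards its only tertiary terminus C10 while the electron pair is taken up as the sulfonyl-stabilised C2=C3 enolate 17, so that the five-membered ring C2–C3–C4–C5–C10 becomes six-membered ring A with C1 inside it, and the C8=C9 allylsilane attacks C10 and loses its silyl group to leave the C8=C17 methylene. The closest known reaction types are the Lewis-acid opening of acylcyclopropanes with olefin participation, the homo-conjugate addition of allylsilanes to doubly activated cyclopropanes and the acid-induced thujane-to-p-menthane ring enlargement, and what is new is their combination on the inner bond of a fused cyclopropane. Ring A arises by enlargement without a new bond, and ring B closes through a chair by an attack that is 6-endo-trig at the alkene and 6-exo-tet at C10. C10 is set by backside attack anti to the departing C2 (inversion), a trajectory that the C5 chain anti to the cyclopropane CH2 reaches with a gauche C6–C5–C10–C9 arrangement, and an open cation should give the same trans-decalin because the chain is equatorial and the smaller methyl goes axial beside the C4 gem-dimethyl group; C9 is set by the Z-allylsilane geometry (C11 trans to C7 ends equatorial, H9 axial and anti to C20); C2 is epimerisable, settles equatorial and is erased in step 12. The step needs inner-bond (C2–C10) rather than outer-bond (C2–C1) cleavage, which is secured by tertiary versus primary cation character, six- versus seven-membered closure and a sulfonyl group whose carbanion stabilisation does not depend on overlap with the ring carbonyl. It also needs cyclisation to outrun proton loss and protodesilylation, which the hindered base and the low temperature support.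

Step 12
Reactants: 18 methyl 3-oxo-2α-(phenylsulfonyl)labda-8(17),13E-dien-15-oate
Product: 19 methyl 3-oxolabda-8(17),13E-dien-15-oate
Conditions: SmI2 (2.5 equiv), THF/MeOH, −78 °C
Reagents that add atoms: none
Why: The single-electron reductive cleavage of an α-keto sulfone by SmI2 (reduction of α-heterosubstituted ketones) should remove the activating group at −78 °C without touching the isolated or the ester-conjugated alkene.

Step 13
Reactants: 19 methyl 3-oxolabda-8(17),13E-dien-15-oate
Product: 20 methyl 3β-hydroxylabda-8(17),13E-dien-15-oate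
Conditions: NaBH4, MeOH/CH2Cl2, 0 °C
Reagents that add atoms: none
Why: Borohydride reduction of a 4,4-dimethyl-3-ketone in a trans-decalin should deliver hydride from the α face, the β face being shielded by the axial C4 and C10 methyl groups, and so set C3 as the equatorial 3β (3S) alcohol.

Step 14
Reactants: 20 methyl 3β-hydroxylabda-8(17),13E-dien-15-oate
Product: 21 3β-hydroxylabda-8(17),13E-dien-15-oic acid
Conditions: LiOH, THF/MeOH/H2O, 55 °C; then aq. HCl to pH 4, 0 °C
Reagents that add atoms: lithium hydroxide [Li+].[OH-]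
Why: Saponification of the β-methyl enoate is done before acetylation so that no ester selectivity is required, and neither the alkene geometry nor any stereocentre is base-labile.

Step 15
Reactants: 21 3β-hydroxylabda-8(17),13E-dien-15-oic acid
Product: 23 3β-acetoxylabda-8(17),13E-dien-15-oic acid, via mixed anhydride 22 (not isolated)
Conditions: Ac2O, pyridine, DMAP (cat.), 23 °C; then H2O/THF, 23 °C
Reagents that add atoms: acetic anhydride CC(=O)OC(C)=O
Why: DMAP-catalysed acetylation of the equatorial 3β-alcohol proceeds with retention at C3, and the mixed carboxylic anhydride formed at C15 should be hydrolysed selectively by water during work-up.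

## Compound list

1 | 5,6-dihydro-2H-pyran-2-one | O=C1C=CCCO1 | starting material
2 | potassium trifluoro(prop-1-en-2-yl)borate | [K+].C=C(C)[B-](F)(F)F | starting material
3 | (S)-4-(prop-1-en-2-yl)tetrahydro-2H-pyran-2-one | O=C1C[C@@H](C(C)=C)CCO1 | intermediate
4 | (3R,4S)-3-methyl-4-(prop-1-en-2-yl)tetrahydro-2H-pyran-2-one (trans; not isolated) | O=C1[C@H](C)[C@@H](C(C)=C)CCO1 | intermediate
5 | (R)-3,3-dimethyl-4-(prop-1-en-2-yl)tetrahydro-2H-pyran-2-one | O=C1C(C)(C)[C@@H](C(C)=C)CCO1 | intermediate
6 | (R)-6-hydroxy-3,3-dimethyl-1-(phenylsulfonyl)-4-(prop-1-en-2-yl)hexan-2-one | OCC[C@H](C(C)=C)C(C)(C)C(=O)CS(=O)(=O)c1ccccc1 | intermediate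
7 | (R)-1-diazo-6-hydroxy-3,3-dimethyl-1-(phenylsulfonyl)-4-(prop-1-en-2-yl)hexan-2-one | OCC[C@H](C(C)=C)C(C)(C)C(=O)C(=[N+]=[N-])S(=O)(=O)c1ccccc1 | intermediate
8 | methanesulfonate of 7 (not isolated) | CS(=O)(=O)OCC[C@H](C(C)=C)C(C)(C)C(=O)C(=[N+]=[N-])S(=O)(=O)c1ccccc1 | intermediate
9 | (R)-1-diazo-6-iodo-3,3-dimethyl-1-(phenylsulfonyl)-4-(prop-1-en-2-yl)hexan-2-one | ICC[C@H](C(C)=C)C(C)(C)C(=O)C(=[N+]=[N-])S(=O)(=O)c1ccccc1 | intermediate
10 | (1S,4S,5R)-4-(2-iodoethyl)-3,3,5-trimethyl-1-(phenylsulfonyl)bicyclo[3.1.0]hexan-2-one | O=C1C(C)(C)[C@H](CCI)[C@@]2(C)C[C@@]12S(=O)(=O)c3ccccc3 | intermediate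
11 | methyl (2E)-geranate (methyl (E)-3,7-dimethylocta-2,6-dienoate) | CC(C)=CCC/C(C)=C/C(=O)OC | starting material
12 | methyl (E)-3-methyl-6-oxohex-2-enoate | O=CCC/C(C)=C/C(=O)OC | intermediate
13 | methyl (E)-7,7-dichloro-3-methylhepta-2,6-dienoate | ClC(Cl)=CCC/C(C)=C/C(=O)OC | intermediate
14 | alkylzinc iodide of 10 (ZnI in place of I at C7; not isolated) | O=C1C(C)(C)[C@H](CC[Zn]I)[C@@]2(C)C[C@@]12S(=O)(=O)c3ccccc3 | intermediate
15 | (Z)-chloroalkene: C7 trans to C11, Cl on C8, bicyclic core as in 10 | O=C1C(C)(C)[C@H](CC/C(Cl)=C/CC/C(C)=C/C(=O)OC)[C@@]2(C)C[C@@]12S(=O)(=O)c3ccccc3 | intermediate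
16 | (Z)-allylsilane: CH2SiMe3 (C17) on C8 cis to C11, bicyclic core as in 10 | O=C1C(C)(C)[C@H](CC/C(C[Si](C)(C)C)=C/CC/C(C)=C/C(=O)OC)[C@@]2(C)C[C@@]12S(=O)(=O)c3ccccc3 | intermediate
17 | trichlorostannyl C2=C3 enolate of 18 (not isolated) | C=C1CC[C@H]2C(C)(C)C(O[Sn](Cl)(Cl)Cl)=C(S(=O)(=O)c3ccccc3)C[C@]2(C)[C@H]1CC/C(C)=C/C(=O)OC | intermediate
18 | methyl 3-oxo-2α-(phenylsulfonyl)labda-8(17),13E-dien-15-oate | C=C1CC[C@H]2C(C)(C)C(=O)[C@H](S(=O)(=O)c3ccccc3)C[C@]2(C)[C@H]1CC/C(C)=C/C(=O)OC | intermediate
19 | methyl 3-oxolabda-8(17),13E-dien-15-oate | C=C1CC[C@H]2C(C)(C)C(=O)CC[C@]2(C)[C@H]1CC/C(C)=C/C(=O)OC | intermediate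
20 | methyl 3β-hydroxylabda-8(17),13E-dien-15-oate | C=C1CC[C@H]2C(C)(C)[C@@H](O)CC[C@]2(C)[C@H]1CC/C(C)=C/C(=O)OC | intermediate
21 | 3β-hydroxylabda-8(17),13E-dien-15-oic acid | C=C1CC[C@H]2C(C)(C)[C@@H](O)CC[C@]2(C)[C@H]1CC/C(C)=C/C(=O)O | intermediate
22 | acetic 3β-acetoxylabda-8(17),13E-dien-15-oic anhydride (not isolated) | C=C1CC[C@H]2C(C)(C)[C@@H](OC(C)=O)CC[C@]2(C)[C@H]1CC/C(C)=C/C(=O)OC(C)=O | intermediate
23 | 3β-acetoxylabda-8(17),13E-dien-15-oic acid | C=C1CC[C@H]2C(C)(C)[C@@H](OC(C)=O)CC[C@]2(C)[C@H]1CC/C(C)=C/C(=O)O | target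

## Step count and risks

Total step count: 15. Longest linear sequence: 13 (steps 1–6 and 9–15).

**Step 11 (labelled step).** Three processes may compete with the cyclisation:
- chloride-assisted cleavage of the outer C1–C2 bond;
- loss of a proton from the C10 cation before C9 arrives;
- protodesilylation of the allylsilane.

The fallback uses known reaction types only. It sets out from 15 and comes back at 18, and it separates ring enlargement from ring B closure. Compound 15 is opened with TiCl4 in CH2Cl2, which is halide opening of a doubly activated cyclopropane at its most substituted carbon (the thujane-to-p-menthane mode of cleavage). This should give the ring-enlarged 10-chloro-3-oxo-2-sulfonyl cyclohexane F1. The alkenyl chloride of F1 is coupled with Me3SiCH2ZnCl as in step 10 to give the allylsilane tertiary chloride F2. A Lewis-acid-induced intramolecular alkylation of the allylsilane by the tertiary chloride (TiCl4 or ZnCl2, CH2Cl2, −78 °C) then closes ring B and returns 18.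

**Step 6.** Facial selectivity may be poor if ligand control and the bias of the C5 substituent oppose each other. Carbenoid C–H insertion into C6 may also compete. The fallback sets out from 6 and comes back at 10, and it replaces carbenoid delivery by reagent approach anti to the chain on a flat ring.
- The alcohol of 6 is silylated (TBSCl, imidazole) to the silyl ether F3.
- Ozonolysis of the isopropenyl group gives the C10 methyl ketone F4.
- Intramolecular Knoevenagel condensation of C2 with C10 (TiCl4, pyridine, 0 °C, kept cold to avoid epimerisation at C5) gives the 2-(phenylsulfonyl)cyclopent-2-enone F5.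
- Corey–Chaykovsky cyclopropanation (Me3S(O)I, NaH, THF/DMSO) adds the new C1 methylene to C10 from the face anti to the C5 chain and closes on C2, giving the cyclopropane silyl ether F6.
- HF·pyridine frees the cyclopropane alcohol F7.
- Appel iodination (I2, PPh3, imidazole) returns 10.

**Step 10.** Oxidative addition into the hindered alkenyl chloride may be slow, transfer of the silylmethyl group from zinc may be sluggish, and the alkene geometry may erode. The fallback sets out from 15 and comes back at 18, and it gives up the allylsilane. Compound 15 itself is submitted to the conditions of step 11 with the chloroalkene as terminator (chloro-olefin annulation). The α-chloro cation at C8 is hydrolysed on work-up to the 8-ketone methyl 3,8-dioxo-2α-(phenylsulfonyl)-17-norlabd-13E-en-15-oate F8, whose C9 centre can equilibrate to the equatorial side chain. Wittig methylenation with excess Ph3P=CH2 should take place only at C8, because the ylide turns the β-keto sulfone into its enolate and thereby masks C3. This returns 18.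

Further compounds
F1 | step 11 | ring-enlarged tertiary chloride: (Z)-chloroalkene chain on C5 of 4-chloro-4,6,6-trimethyl-2-(phenylsulfonyl)cyclohexanone (C2 epimers) | O=C1C(S(=O)(=O)c2ccccc2)C[C@](C)(Cl)[C@@H](CC/C(Cl)=C/CC/C(C)=C/C(=O)OC)C1(C)C
F2 | step 11 | allylsilane tertiary chloride (F1 with CH2SiMe3 in place of the alkenyl chlorine; C2 epimers) | O=C1C(S(=O)(=O)c2ccccc2)C[C@](C)(Cl)[C@@H](CC/C(C[Si](C)(C)C)=C/CC/C(C)=C/C(=O)OC)C1(C)C
F3 | step 6 | tert-butyldimethylsilyl ether of 6 | CC(C)(C)[Si](C)(C)OCC[C@H](C(C)=C)C(C)(C)C(=O)CS(=O)(=O)c1ccccc1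
F4 | step 6 | C10 methyl ketone from F3 | CC(C)(C)[Si](C)(C)OCC[C@H](C(C)=O)C(C)(C)C(=O)CS(=O)(=O)c1ccccc1
F5 | step 6 | 4-[2-(tert-butyldimethylsilyloxy)ethyl]-3,5,5-trimethyl-2-(phenylsulfonyl)cyclopent-2-enone | O=C1C(S(=O)(=O)c2ccccc2)=C(C)[C@@H](CCO[Si](C)(C)C(C)(C)C)C1(C)C
F6 | step 6 | cyclopropane silyl ether (10 with OTBS in place of I) | O=C1C(C)(C)[C@H](CCO[Si](C)(C)C(C)(C)C)[C@@]2(C)C[C@@]12S(=O)(=O)c3ccccc3
F7 | step 6 | cyclopropane alcohol (10 with OH in place of I) | O=C1C(C)(C)[C@H](CCO)[C@@]2(C)C[C@@]12S(=O)(=O)c3ccccc3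
F8 | step 10 | methyl 3,8-dioxo-2α-(phenylsulfonyl)-17-norlabd-13E-en-15-oate | O=C1CC[C@H]2C(C)(C)C(=O)[C@H](S(=O)(=O)c3ccccc3)C[C@]2(C)[C@H]1CC/C(C)=C/C(=O)OC
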